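**Retrosynthetic overview**
1. Target ⇐ macrocyclic 8,9-acetonide / 14-dioxolane acetal / 15-O-TBDPS lactone; the two angelates, the C11=C13 methylene (Mannich/elimination) and the free 14-CHO and 15-OH come after ring closure.
2. Ten-membered ring: closed last at C9–C10 by an intramolecular iridium-photoredox/nickel decarboxylative C(sp3)–C(sp2) coupling of an α-oxy acid with a (Z)-vinyl iodide (no RCM, no Barbier or NHK allylation).
3. C4=C5: Wittig reaction of a C5 aldehyde with a formyl-stabilised ylide carrying C1–C4, C10, C14 and C15 (from 5-bromopent-1-ene).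
4. C7–C8: photoredox decarboxylative Giese addition of the dioxolanyl radical from L-tartrate monoester to (S)-5-(hydroxymethyl)butenolide; C6 and C9 come from the chiral pool and dictate C7 and C8, and tartaric acid ends as a C8–C9 linchpin that has lost both carboxyl carbons.
5. Ring order: γ-lactone (already in the butenolide) and dioxolane (already in the tartrate) first, ten-membered carbocycle in step 13, exocyclic methylene afterwards.

Assumption: germacrane numbering (C1–C15; lactone C12–O–C6, C14 on C10, C15 on C4) is used for locants; 1, 4, 7 and all reagents are taken as commercial; both ring alkenes are ring-cis, which is E in CIP terms because C14 and C15 outrank the ring carbons.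

**Route**

Step 1
Reactants: 1 dimethyl (4R,5R)-2,2-dimethyl-1,3-dioxolane-4,5-dicarboxylate
Product: 3 (4R,5R)-5-(methoxycarbonyl)-2,2-dimethyl-1,3-dioxolane-4-carboxylic acid, via potassium carboxylate 2 (not isolated)
Conditions: KOH (1.0 equiv), MeOH, 0 °C to rt; then 1 M HCl to pH 2
Reagents that add atoms: potassium hydroxide, [K+].[OH-]
Why: Mono-saponification of a C2-symmetric diester (ester hydrolysis): the two esters are homotopic and the first carboxylate formed slows the second hydrolysis, so one carboxyl is freed without touching a stereocentre.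

Step 2
Reactants: 3 tartrate monoacid; 4 (5S)-5-(hydroxymethyl)furan-2(5H)-one
Product: 5 methyl (4R,5S)-5-[(2S,3S)-2-(hydroxymethyl)-5-oxooxolan-3-yl]-2,2-dimethyl-1,3-dioxolane-4-carboxylate
Conditions: 3 (1.5 equiv), Ir[dF(CF3)ppy]2(dtbbpy)PF6 (1 mol%), K2HPO4 (1.2 equiv), DMF, blue LEDs (450 nm), rt
Reagents that add atoms: none
Why: Photoredox decarboxylative Giese (radical conjugate) addition: oxidation of the carboxylate and loss of CO2 give a nucleophilic dioxolan-4-yl radical that adds to the butenolide β-carbon C7 anti to the C6 CH2OH group (trans-lactone, 7S) and through its face anti to the C9 CO2Me group (trans-dioxolane, 8S), so both new centres are dictated by the neighbouring chiral-pool centres.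

Step 3
Reactants: 5 hydroxymethyl lactone ester
Product: 6 methyl (4R,5S)-5-[(2S,3R)-2-formyl-5-oxooxolan-3-yl]-2,2-dimethyl-1,3-dioxolane-4-carboxylate
Conditions: Dess–Martin periodinane, CH2Cl2, 0 °C to rt
Reagents that add atoms: none
Why: Dess–Martin oxidation of the primary alcohol under near-neutral conditions gives the α-acyloxy aldehyde without epimerising C6 (trans to C7 is also the thermodynamic arrangement); the changed ring descriptor is a CIP priority effect only.

Step 4
Reactants: 7 5-bromopent-1-ene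
Product: 8 (2E)-6-bromohex-2-enal
Conditions: crotonaldehyde (5 equiv), second-generation Hoveyda–Grubbs catalyst RuCl2(H2IMes)(=CH-C6H4-2-OiPr) (2 mol%), CH2Cl2, 40 °C
Reagents that add atoms: crotonaldehyde, C/C=C/C=O
Why: Olefin cross-metathesis of a terminal alkene with excess crotonaldehyde gives the conjugated (E)-enal under thermodynamic control with loss of propene.

Step 5
Reactants: 8 bromo enal
Product: 9 (2Z)-6-bromo-2-iodohex-2-enal
Conditions: I2, DMAP (20 mol%), K2CO3, THF/H2O (1:1), rt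
Reagents that add atoms: iodine, [I][I]
Why: α-Iodination of an enal by a Baylis–Hillman-type addition–elimination (DMAP conjugate addition, iodination of the enolate, E1cB loss of DMAP) gives the (Z)-α-iodoenal with CHO trans to the chain, the geometry later needed at C1=C10.

Step 6
Reactants: 9 iodo enal
Product: 10 2-[(1Z)-5-bromo-1-iodopent-1-en-1-yl]-1,3-dioxolane
Conditions: Me3SiOCH2CH2OSiMe3, Me3SiOTf (5 mol%), CH2Cl2, −78 to −20 °C
Reagents that add atoms: 1,2-bis(trimethylsilyloxy)ethane, C[Si](C)(C)OCCO[Si](C)(C)C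
Why: Noyori acetalisation (aprotic, low temperature) masks the aldehyde as a 1,3-dioxolane without conjugate addition or alkene migration, so the (Z)-geometry is kept.

Step 7
Reactants: 10 bromo acetal
Product: 11 [(4Z)-5-(1,3-dioxolan-2-yl)-5-iodopent-4-en-1-yl]triphenylphosphonium bromide
Conditions: PPh3, MeCN, reflux
Reagents that add atoms: triphenylphosphine, c1ccc(cc1)P(c1ccccc1)c1ccccc1
Why: SN2 quaternisation of triphenylphosphine by the primary bromide; vinyl iodide and acetal are inert under these neutral conditions.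

Step 8
Reactants: 11 phosphonium bromide
Product: 13 (5Z)-6-(1,3-dioxolan-2-yl)-6-iodo-2-(triphenyl-λ5-phosphanylidene)hex-5-enal, via phosphonium ylide 12 (not isolated)
Conditions: NaN(SiMe3)2 (1.05 equiv), THF, −78 °C; then HCO2Et, −78 °C to rt
Reagents that add atoms: ethyl formate, CCOC=O
Why: C-Formylation of a non-stabilised ylide (ylide acylation): the ylide attacks ethyl formate and the released ethoxide deprotonates the acylphosphonium ion to give the isolable formyl-stabilised ylide, the phosphonium α-CH2 being deprotonated far faster at −78 °C than the vinyl iodide can eliminate.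

Step 9
Reactants: 6 lactone aldehyde; 13 formyl ylide
Product: 14 methyl (4R,5S)-5-[(2R,3S)-2-[(1E,5Z)-6-(1,3-dioxolan-2-yl)-2-formyl-6-iodohexa-1,5-dien-1-yl]-5-oxooxolan-3-yl]-2,2-dimethyl-1,3-dioxolane-4-carboxylate
Conditions: toluene, 80 °C
Reagents that add atoms: none
Why: Wittig olefination with a formyl-stabilised ylide gives the (E)-2-substituted enal (CHO trans to C6, hence C3 cis to C6, the ring-cis 4,5-alkene of the target), and the weakly basic ylide leaves C6 intact.

Step 10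
Reactants: 14 enal
Product: 15 methyl (4R,5S)-5-[(2R,3S)-2-[(1E,5Z)-6-(1,3-dioxolan-2-yl)-2-(hydroxymethyl)-6-iodohexa-1,5-dien-1-yl]-5-oxooxolan-3-yl]-2,2-dimethyl-1,3-dioxolane-4-carboxylate
Conditions: NaBH4, CeCl3·7H2O, MeOH, −78 °C
Reagents that add atoms: none
Why: Luche reduction reduces only the enal carbonyl (1,2-selective) to the C15 allylic alcohol; lactone, methyl ester, acetal and vinyl iodide are untouched at −78 °C.

Step 11
Reactants: 15 allylic alcohol
Product: 16 methyl (4R,5S)-5-[(2R,3S)-2-[(1E,5Z)-2-{[(tert-butyldiphenylsilyl)oxy]methyl}-6-(1,3-dioxolan-2-yl)-6-iodohexa-1,5-dien-1-yl]-5-oxooxolan-3-yl]-2,2-dimethyl-1,3-dioxolane-4-carboxylate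
Conditions: TBDPSCl, imidazole, CH2Cl2, rt
Reagents that add atoms: tert-butyl(chloro)diphenylsilane, CC(C)(C)[Si](Cl)(c1ccccc1)c1ccccc1
Why: Silylation of the primary allylic alcohol gives an acid- and base-robust ether that carries the 15-OH to the last step.

Step 12
Reactants: 16 silyl ether methyl ester
Product: 18 (4R,5S)-5-[(2R,3S)-2-[(1E,5Z)-2-{[(tert-butyldiphenylsilyl)oxy]methyl}-6-(1,3-dioxolan-2-yl)-6-iodohexa-1,5-dien-1-yl]-5-oxooxolan-3-yl]-2,2-dimethyl-1,3-dioxolane-4-carboxylic acid, via lithium carboxylate 17 (not isolated)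
Conditions: LiOH·H2O (1.2 equiv), THF/H2O (3:1), 0 °C; then 0.5 M HCl to pH 4
Reagents that add atoms: lithium hydroxide, [Li+].[OH-]
Why: Saponification of the doubly O-activated methyl ester, the fastest-hydrolysing carbonyl in 16 (any lactone that opens recloses on acidification); epimerisation at C9 would be harmless because this centre becomes a radical in step 13.

Step 13
Reactants: 18 iodo acid
Product: 19 (1(10)E,4E,6R,7S,8S,9S)-15-(tert-butyldiphenylsilyloxy)-14,14-(ethylenedioxy)-8,9-(isopropylidenedioxy)-13-norgermacra-1(10),4-dien-12,6-olide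
Conditions: Ir[dF(CF3)ppy]2(dtbbpy)PF6 (2 mol%), NiCl2·(MeOCH2CH2OMe) (30 mol%), 4,4′-di-tert-butyl-2,2′-bipyridine (35 mol%), DBU (1.5 equiv), DMSO (2 mM), blue LEDs, 25 °C
Reagents that add atoms: none
Why: Proposed new method: an intramolecular, ring-closing version of the known intermolecular iridium-photoredox/nickel decarboxylative vinylation of α-oxy acids (closest known reaction type): the excited photocatalyst oxidises the carboxylate, CO2 is lost, the C9 dioxolanyl radical and the vinyl iodide of the same molecule meet at one bipyridine-ligated nickel centre (zerovalent nickel inserts into C–I, radical capture gives trivalent nickel) and reductive elimination forges C9–C10 with retention of the iodoalkene geometry (ring-cis 1(10)-alkene) and anti to the lactone-bearing C8 substituent (trans-dioxolane, 9S), while high dilution suppresses oligomers, the two cis-alkenes and the trans-lactone pre-fold the chain, and 5-exo attack of the radical on C5 is disfavoured because it would create a trans-fused bicyclo[3.3.0]octane.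

Step 14
Reactants: 19 macrocyclic lactone
Product: 21 (1(10)E,4E,6R,7S,8S,9S,11RS)-15-(tert-butyldiphenylsilyloxy)-13-(dimethylamino)-14,14-(ethylenedioxy)-8,9-(isopropylidenedioxy)germacra-1(10),4-dien-12,6-olide, via lithium enolate 20 (not isolated)
Conditions: LiN(SiMe3)2, THF, −78 °C; then CH2=NMe2+ I−, −78 to 0 °C
Reagents that add atoms: N,N-dimethylmethyleneiminium iodide (Eschenmoser's salt), C=[N+](C)C.[I-]
Why: Mannich aminomethylation of the lactone enolate with Eschenmoser's salt; the lactone α-CH2 is the only acidic site and the C11 configuration is irrelevant because C11 becomes sp2 in step 15.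

Step 15
Reactants: 21 Mannich base
Product: 23 (1(10)E,4E,6R,7S,8S,9S)-15-(tert-butyldiphenylsilyloxy)-14,14-(ethylenedioxy)-8,9-(isopropylidenedioxy)germacra-1(10),4,11(13)-trien-12,6-olide, via ammonium iodide 22 (not isolated)
Conditions: MeI, MeOH, rt; then DBU, CH2Cl2, rt
Reagents that add atoms: none
Why: Exhaustive N-methylation followed by base-induced E1cB (Hofmann-type) loss of trimethylamine, the classical two-stage α-methylenation of a γ-lactone, installs the exocyclic 11(13)-alkene only after all radical chemistry is finished.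

Step 16
Reactants: 23 acetonide
Product: 24 (1(10)E,4E,6R,7R,8S,9S)-15-(tert-butyldiphenylsilyloxy)-14,14-(ethylenedioxy)-8,9-dihydroxygermacra-1(10),4,11(13)-trien-12,6-olide
Conditions: AcOH/H2O (4:1), 35 °C
Reagents that add atoms: none
Why: Selective acid hydrolysis of the strained trans-fused isopropylidene ketal, expected to cleave much faster than the aldehyde-derived dioxolane at C14 (kept so that the freed 8-OH cannot form a lactol with a C14 aldehyde) and leaving the TBDPS ether intact; the 7R descriptor is a CIP priority change, not an inversion.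

Step 17
Reactants: 24 diol
Product: 25 (1(10)E,4E,6R,7S,8S,9S)-8,9-bis(angeloyloxy)-15-(tert-butyldiphenylsilyloxy)-14,14-(ethylenedioxy)germacra-1(10),4,11(13)-trien-12,6-olide
Conditions: angelic acid (6 equiv), 2,4,6-trichlorobenzoyl chloride (6 equiv), Et3N (8 equiv), toluene, rt; then 24, 75 °C
Reagents that add atoms: angelic acid ((Z)-2-methylbut-2-enoic acid), C/C=C(/C)C(=O)O
Why: Yamaguchi-type esterification through the preformed mixed anhydride, the established way of making angelates without Z-to-E isomerisation to tiglates, acylates both secondary alcohols with retention at C8 and C9.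

Step 18
Reactants: 25 bis-angelate
Product: 27 (1(10)E,4E,6R,7S,8S,9S)-8,9-bis(angeloyloxy)-15-hydroxy-14-oxogermacra-1(10),4,11(13)-trien-12,6-olide (CNP0139154.1), via acetal alcohol 26 (not isolated)
Conditions: HF·pyridine, pyridine, THF, 0 °C to rt; concentrate; then 2 M aq. HCl/THF (1:3), rt
Reagents that add atoms: water, O
Why: Fluoride-mediated desilylation frees the 15-OH and acid-catalysed acetal hydrolysis then unveils the conjugated C14 aldehyde; angelates, α-methylene lactone and all four stereocentres are inert to both stages.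

**Compound list**

1 | dimethyl (4R,5R)-2,2-dimethyl-1,3-dioxolane-4,5-dicarboxylate (dimethyl 2,3-O-isopropylidene-L-tartrate) | COC(=O)[C@@H]1OC(C)(C)O[C@H]1C(=O)OC | starting material
2 | potassium (4R,5R)-5-(methoxycarbonyl)-2,2-dimethyl-1,3-dioxolane-4-carboxylate | COC(=O)[C@@H]1OC(C)(C)O[C@H]1C(=O)[O-].[K+] | intermediate
3 | (4R,5R)-5-(methoxycarbonyl)-2,2-dimethyl-1,3-dioxolane-4-carboxylic acid | COC(=O)[C@@H]1OC(C)(C)O[C@H]1C(=O)O | intermediate
4 | (5S)-5-(hydroxymethyl)furan-2(5H)-one | OC[C@H]1OC(=O)C=C1 | starting material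
5 | methyl (4R,5S)-5-[(2S,3S)-2-(hydroxymethyl)-5-oxooxolan-3-yl]-2,2-dimethyl-1,3-dioxolane-4-carboxylate | O=C1C[C@H]([C@@H]2OC(C)(C)O[C@H]2C(=O)OC)[C@@H](CO)O1 | intermediate
6 | methyl (4R,5S)-5-[(2S,3R)-2-formyl-5-oxooxolan-3-yl]-2,2-dimethyl-1,3-dioxolane-4-carboxylate | O=C1C[C@H]([C@@H]2OC(C)(C)O[C@H]2C(=O)OC)[C@@H](C=O)O1 | intermediate
7 | 5-bromopent-1-ene | C=CCCCBr | starting material
8 | (2E)-6-bromohex-2-enal | O=C/C=C/CCCBr | intermediate
9 | (2Z)-6-bromo-2-iodohex-2-enal | O=C/C(I)=C/CCCBr | intermediate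
10 | 2-[(1Z)-5-bromo-1-iodopent-1-en-1-yl]-1,3-dioxolane | O1CCOC1/C(I)=C/CCCBr | intermediate
11 | [(4Z)-5-(1,3-dioxolan-2-yl)-5-iodopent-4-en-1-yl]triphenylphosphonium bromide | O1CCOC1/C(I)=C/CCC[P+](c1ccccc1)(c1ccccc1)c1ccccc1.[Br-] | intermediate
12 | [(4Z)-5-(1,3-dioxolan-2-yl)-5-iodopent-4-en-1-ylidene]triphenyl-λ5-phosphane | O1CCOC1/C(I)=C/CCC=P(c1ccccc1)(c1ccccc1)c1ccccc1 | intermediate
13 | (5Z)-6-(1,3-dioxolan-2-yl)-6-iodo-2-(triphenyl-λ5-phosphanylidene)hex-5-enal | O1CCOC1/C(I)=C/CCC(C=O)=P(c1ccccc1)(c1ccccc1)c1ccccc1 | intermediate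
14 | methyl (4R,5S)-5-[(2R,3S)-2-[(1E,5Z)-6-(1,3-dioxolan-2-yl)-2-formyl-6-iodohexa-1,5-dien-1-yl]-5-oxooxolan-3-yl]-2,2-dimethyl-1,3-dioxolane-4-carboxylate | O=C1C[C@H]([C@@H]2OC(C)(C)O[C@H]2C(=O)OC)[C@@H](/C=C(/C=O)CC/C=C(/C2OCCO2)I)O1 | intermediate
15 | methyl (4R,5S)-5-[(2R,3S)-2-[(1E,5Z)-6-(1,3-dioxolan-2-yl)-2-(hydroxymethyl)-6-iodohexa-1,5-dien-1-yl]-5-oxooxolan-3-yl]-2,2-dimethyl-1,3-dioxolane-4-carboxylate | O=C1C[C@H]([C@@H]2OC(C)(C)O[C@H]2C(=O)OC)[C@@H](/C=C(/CO)CC/C=C(/C2OCCO2)I)O1 | intermediate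
16 | methyl (4R,5S)-5-[(2R,3S)-2-[(1E,5Z)-2-{[(tert-butyldiphenylsilyl)oxy]methyl}-6-(1,3-dioxolan-2-yl)-6-iodohexa-1,5-dien-1-yl]-5-oxooxolan-3-yl]-2,2-dimethyl-1,3-dioxolane-4-carboxylate | O=C1C[C@H]([C@@H]2OC(C)(C)O[C@H]2C(=O)OC)[C@@H](/C=C(/CO[Si](c2ccccc2)(c2ccccc2)C(C)(C)C)CC/C=C(/C2OCCO2)I)O1 | intermediate
17 | lithium carboxylate of acid 18 | O=C1C[C@H]([C@@H]2OC(C)(C)O[C@H]2C(=O)[O-])[C@@H](/C=C(/CO[Si](c2ccccc2)(c2ccccc2)C(C)(C)C)CC/C=C(/C2OCCO2)I)O1.[Li+] | intermediate
18 | (4R,5S)-5-[(2R,3S)-2-[(1E,5Z)-2-{[(tert-butyldiphenylsilyl)oxy]methyl}-6-(1,3-dioxolan-2-yl)-6-iodohexa-1,5-dien-1-yl]-5-oxooxolan-3-yl]-2,2-dimethyl-1,3-dioxolane-4-carboxylic acid | O=C1C[C@H]([C@@H]2OC(C)(C)O[C@H]2C(=O)O)[C@@H](/C=C(/CO[Si](c2ccccc2)(c2ccccc2)C(C)(C)C)CC/C=C(/C2OCCO2)I)O1 | intermediate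
19 | (1(10)E,4E,6R,7S,8S,9S)-15-(tert-butyldiphenylsilyloxy)-14,14-(ethylenedioxy)-8,9-(isopropylidenedioxy)-13-norgermacra-1(10),4-dien-12,6-olide | C1C(=O)O[C@@H]2/C=C(/CO[Si](c3ccccc3)(c3ccccc3)C(C)(C)C)CC/C=C(/C3OCCO3)[C@@H]3OC(C)(C)O[C@H]3[C@@H]12 | intermediate
20 | lithium enolate of 19 (C11=C12–OLi) | C1=C([O-])O[C@@H]2/C=C(/CO[Si](c3ccccc3)(c3ccccc3)C(C)(C)C)CC/C=C(/C3OCCO3)[C@@H]3OC(C)(C)O[C@H]3[C@@H]12.[Li+] | intermediate
21 | (1(10)E,4E,6R,7S,8S,9S,11RS)-15-(tert-butyldiphenylsilyloxy)-13-(dimethylamino)-14,14-(ethylenedioxy)-8,9-(isopropylidenedioxy)germacra-1(10),4-dien-12,6-olide | CN(C)CC1C(=O)O[C@@H]2/C=C(/CO[Si](c3ccccc3)(c3ccccc3)C(C)(C)C)CC/C=C(/C3OCCO3)[C@@H]3OC(C)(C)O[C@H]3[C@@H]12 | intermediate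
22 | 13-(trimethylammonio) analogue of 21 as its iodide | C[N+](C)(C)CC1C(=O)O[C@@H]2/C=C(/CO[Si](c3ccccc3)(c3ccccc3)C(C)(C)C)CC/C=C(/C3OCCO3)[C@@H]3OC(C)(C)O[C@H]3[C@@H]12.[I-] | intermediate
23 | (1(10)E,4E,6R,7S,8S,9S)-15-(tert-butyldiphenylsilyloxy)-14,14-(ethylenedioxy)-8,9-(isopropylidenedioxy)germacra-1(10),4,11(13)-trien-12,6-olide | C=C1C(=O)O[C@@H]2/C=C(/CO[Si](c3ccccc3)(c3ccccc3)C(C)(C)C)CC/C=C(/C3OCCO3)[C@@H]3OC(C)(C)O[C@H]3[C@@H]12 | intermediate
24 | (1(10)E,4E,6R,7R,8S,9S)-15-(tert-butyldiphenylsilyloxy)-14,14-(ethylenedioxy)-8,9-dihydroxygermacra-1(10),4,11(13)-trien-12,6-olide | C=C1C(=O)O[C@@H]2/C=C(/CO[Si](c3ccccc3)(c3ccccc3)C(C)(C)C)CC/C=C(/C3OCCO3)[C@H](O)[C@@H](O)[C@@H]12 | intermediate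
25 | (1(10)E,4E,6R,7S,8S,9S)-8,9-bis(angeloyloxy)-15-(tert-butyldiphenylsilyloxy)-14,14-(ethylenedioxy)germacra-1(10),4,11(13)-trien-12,6-olide | C=C1C(=O)O[C@@H]2/C=C(/CO[Si](c3ccccc3)(c3ccccc3)C(C)(C)C)CC/C=C(/C3OCCO3)[C@H](OC(=O)/C(C)=C\C)[C@@H](OC(=O)/C(C)=C\C)[C@@H]12 | intermediate
26 | (1(10)E,4E,6R,7S,8S,9S)-8,9-bis(angeloyloxy)-14,14-(ethylenedioxy)-15-hydroxygermacra-1(10),4,11(13)-trien-12,6-olide | C=C1C(=O)O[C@@H]2/C=C(/CO)CC/C=C(/C3OCCO3)[C@H](OC(=O)/C(C)=C\C)[C@@H](OC(=O)/C(C)=C\C)[C@@H]12 | intermediate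
27 | (1(10)E,4E,6R,7S,8S,9S)-8,9-bis(angeloyloxy)-15-hydroxy-14-oxogermacra-1(10),4,11(13)-trien-12,6-olide (CNP0139154.1) | C=C1C(=O)O[C@@H]2/C=C(/CO)CC/C=C(/C=O)[C@H](OC(=O)/C(C)=C\C)[C@@H](OC(=O)/C(C)=C\C)[C@@H]12 | target

**Totals and risks**

Total step count: 18. Longest linear sequence: 15 steps (7 to 27, steps 4–18); the tartrate line (1 to 27) is 13 steps.

Three steps most likely to fail:

- **Step 13 (ring-closing decarboxylative vinylation).** Risks are oligomerisation, protodecarboxylation and formation of the cis-fused C9 epimer. The fallback sets out from 18 and comes back at 19. Acid 18 is esterified with N-hydroxyphthalimide (DIC, DMAP cat., CH2Cl2) to the redox-active N-(acyloxy)phthalimide ester F1. A nickel-catalysed reductive cross-electrophile macrocyclisation (NiBr2·(MeOCH2CH2OMe), 4,4′-di-tert-butyl-2,2′-bipyridine, Zn, DMA, 2 mM, rt) then generates the C9 radical by single-electron reduction instead of photo-oxidation, with no photocatalyst and no base, and closes C9–C10 to give 19.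

- **Step 2 (Giese union of the two chirons).** Risks are base-mediated racemisation of butenolide 4 through its dienolate, sluggish addition to a β-substituted acceptor and facial leakage. The fallback sets out from 3 and comes back at 5. Acid 3 is converted (1-hydroxypyridine-2(1H)-thione, DCC, CH2Cl2, dark) into the thiohydroxamate (Barton) ester F2. Visible-light photolysis of F2 with 4 under neutral conditions runs as a radical chain with group transfer and gives the α-(pyridin-2-ylsulfanyl) lactone F3. Bu3SnH/AIBN (toluene, 80 °C) removes the sulfur group and returns 5.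

- **Step 17 (double angeloylation).** Risks are the hindered 8-OH, isomerisation to tiglate and base-induced 6,12- to 8,12-translactonisation. The fallback sets out from 24 and comes back at 25. Diol 24 is acylated with 2-[bis(2,2,2-trifluoroethoxy)phosphoryl]propanoic acid (DCC, DMAP, CH2Cl2) to the bis(phosphonopropionate) F4. A double Still–Gennari olefination with acetaldehyde (KN(SiMe3)2, 18-crown-6, THF, −78 °C) then builds both (Z)-2-methylbut-2-enoates on the molecule and gives 25.

**Further compounds**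

F1 | step 13 | 1,3-dioxoisoindolin-2-yl ester of acid 18 | O=C1C[C@H]([C@@H]2OC(C)(C)O[C@H]2C(=O)ON2C(=O)c3ccccc3C2=O)[C@@H](/C=C(/CO[Si](c2ccccc2)(c2ccccc2)C(C)(C)C)CC/C=C(/C2OCCO2)I)O1
F2 | step 2 | methyl (4R,5R)-2,2-dimethyl-5-{[(2-thioxopyridin-1(2H)-yl)oxy]carbonyl}-1,3-dioxolane-4-carboxylate | COC(=O)[C@@H]1OC(C)(C)O[C@H]1C(=O)ON1C=CC=CC1=S
F3 | step 2 | methyl (4R,5S)-5-[(2S,3S)-2-(hydroxymethyl)-5-oxo-4-(pyridin-2-ylsulfanyl)oxolan-3-yl]-2,2-dimethyl-1,3-dioxolane-4-carboxylate (sulfur-bearing carbon unassigned) | O=C1C(Sc2ccccn2)[C@H]([C@@H]2OC(C)(C)O[C@H]2C(=O)OC)[C@@H](CO)O1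
F4 | step 17 | 8,9-bis{2-[bis(2,2,2-trifluoroethoxy)phosphoryl]propanoyl} ester of diol 24 | C=C1C(=O)O[C@@H]2/C=C(/CO[Si](c3ccccc3)(c3ccccc3)C(C)(C)C)CC/C=C(/C3OCCO3)[C@H](OC(=O)C(C)P(=O)(OCC(F)(F)F)OCC(F)(F)F)[C@@H](OC(=O)C(C)P(=O)(OCC(F)(F)F)OCC(F)(F)F)[C@@H]12
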